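**Plan**
- Retrosynthesis: the depside ester is cut at the aryl C–C(=O) bond and, with it, at the C(=O)–O bond, so the carbonyl carbon comes from CO. The pieces are an aryl iodide, CO and a phenol.
- Enabling feature: the ester carbonyl sits between C1 of the upper 2,4-dioxygenated ring (flanked by an O-substituent and the CH2 side chain) and the 4-oxygen of the lower resorcylate ring. This is the connectivity an aroyl-palladium gives when a phenoxide captures it. Both benzene rings carry the same 2,4-dihydroxy-6-(2-oxoheptyl)benzoyl pattern, so one iodoarene 7 serves twice.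
- Forward order: side chain on 3,5-bis(benzyloxy)benzaldehyde (nitroaldol, reductive hydrolysis), dioxolane, ring iodination; one portion of 7 is converted into the lower-half phenol 10; 7 + CO + 10 are joined; the ketals are hydrolysed and the benzyl groups removed.
- No ring is formed; both arenes are bought. The dioxolanes block isocoumarin formation at the acyl-palladium stage.
- Stereochemistry: the target has no stereocentre and no stereogenic double bond, so there is nothing to control.

Key step: step 7

Assumption: the target is achiral, so "single enantiomer" needs no measure; 3,5-bis(benzyloxy)benzaldehyde and 1-nitrohexane are taken as commercial.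

**Step 1**
Reactants: 1 3,5-bis(benzyloxy)benzaldehyde; 2 1-nitrohexane
Product: 3 (E)-1,3-bis(benzyloxy)-5-(2-nitrohept-1-en-1-yl)benzene
Conditions: NH4OAc (cat.), AcOH, 100 °C
Reagents that add atoms: none
Why: Henry (nitroaldol) condensation with in-situ dehydration should give the conjugated nitroalkene; its geometry is irrelevant because the double bond is reduced in step 2.

**Step 2**
Reactants: 3 (E)-1,3-bis(benzyloxy)-5-(2-nitrohept-1-en-1-yl)benzene
Product: 5 1-[3,5-bis(benzyloxy)phenyl]heptan-2-one, via ketimine 4 (not isolated)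
Conditions: Fe powder, AcOH, 90 °C; aqueous work-up
Reagents that add atoms: water, O
Why: Iron in acetic acid should reduce the nitroalkene to the ketimine, which hydrolyses to the benzyl ketone (the classical nitroalkene-to-ketone reductive hydrolysis); benzyl ethers are inert to these conditions.

**Step 3**
Reactants: 5 1-[3,5-bis(benzyloxy)phenyl]heptan-2-one
Product: 6 2-[3,5-bis(benzyloxy)benzyl]-2-pentyl-1,3-dioxolane
Conditions: ethylene glycol, p-TsOH (cat.), toluene, reflux, Dean–Stark
Reagents that add atoms: ethylene glycol, OCCO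
Why: Acid-catalysed ketalisation with azeotropic removal of water should mask the enolisable ketone before any acyl-palladium is generated next to it.

**Step 4**
Reactants: 6 2-[3,5-bis(benzyloxy)benzyl]-2-pentyl-1,3-dioxolane
Product: 7 2-[3,5-bis(benzyloxy)-2-iodobenzyl]-2-pentyl-1,3-dioxolane
Conditions: NIS (1.05 equiv), MeCN, 0 °C to rt, dark
Reagents that add atoms: N-iodosuccinimide, O=C1CCC(=O)N1I
Why: Electrophilic aromatic iodination of a 5-alkylresorcinol diether should go to the position para to one benzyloxy group and ortho to the alkyl group, not to the crowded carbon between the two ether oxygens; the acid-free medium keeps the dioxolane intact.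

**Step 5**
Reactants: 7 2-[3,5-bis(benzyloxy)-2-iodobenzyl]-2-pentyl-1,3-dioxolane
Product: 8 benzyl 2,4-bis(benzyloxy)-6-[(2-pentyl-1,3-dioxolan-2-yl)methyl]benzoate
Conditions: Pd(OAc)2 (5 mol%), Xantphos (6 mol%), CO (1 atm), BnOH, Et3N, toluene, 80 °C
Reagents that add atoms: carbon monoxide, [C-]#[O+]; benzyl alcohol, OCc1ccccc1
Why: Palladium-catalysed alkoxycarbonylation of an aryl iodide (oxidative addition, CO insertion, alcoholysis of the aroyl-palladium) should give the benzyl ester; the ketal excludes trapping by a side-chain enol.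

**Step 6**
Reactants: 8 benzyl 2,4-bis(benzyloxy)-6-[(2-pentyl-1,3-dioxolan-2-yl)methyl]benzoate
Product: 10 benzyl 2,4-dihydroxy-6-[(2-pentyl-1,3-dioxolan-2-yl)methyl]benzoate, via dihydroxy acid 9 (not isolated)
Conditions: H2 (1 atm), 10% Pd/C, THF, rt; filter, concentrate; BnBr (1.0 equiv), KHCO3, DMF, rt
Reagents that add atoms: benzyl bromide, BrCc1ccccc1
Why: Hydrogenolysis should remove all three benzyl groups, and the crude acid is then alkylated at the carboxylate only, since hydrogencarbonate does not deprotonate the phenols (the standard preparation of benzyl resorcylates); telescoping limits contact of the free acid with its own ketal.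

**Step 7**
Reactants: 7 2-[3,5-bis(benzyloxy)-2-iodobenzyl]-2-pentyl-1,3-dioxolane; 10 benzyl 2,4-dihydroxy-6-[(2-pentyl-1,3-dioxolan-2-yl)methyl]benzoate
Product: 11 benzyl 4-{[2,4-bis(benzyloxy)-6-[(2-pentyl-1,3-dioxolan-2-yl)methyl]benzoyl]oxy}-2-hydroxy-6-[(2-pentyl-1,3-dioxolan-2-yl)methyl]benzoate
Conditions: Pd(OAc)2 (5 mol%), Xantphos (10 mol%), CO (1 atm), Et3N, toluene, 80 °C
Reagents that add atoms: carbon monoxide, [C-]#[O+]
Why: Pd(0) should add oxidatively to the C–I bond of 7, CO should insert to give the 2,6-disubstituted aroyl-palladium(II), and the triethylammonium phenoxide of 10 should capture it, so that the aryl C–C(=O) bond and the C(=O)–O bond of the depside form in one three-component operation. The closest known reaction type is the palladium-catalysed aryloxycarbonylation of aryl iodides with phenols under CO. No ring is closed and no stereocentre is created. The step needs site selectivity between the two phenols of 10: the 2-OH is held in a hydrogen bond to the benzyl ester carbonyl and is flanked by it, so the more acidic, unhindered 4-OH should react. It also needs chemoselectivity against intramolecular capture of the aroyl-palladium by a side-chain enol (isocoumarin formation), which the dioxolane of 7 excludes. Direct C–O coupling without CO is disfavoured by the two ortho substituents, which favour CO insertion, and by the wide-bite-angle ligand under a CO atmosphere.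

**Step 8**
Reactants: 11 benzyl 4-{[2,4-bis(benzyloxy)-6-[(2-pentyl-1,3-dioxolan-2-yl)methyl]benzoyl]oxy}-2-hydroxy-6-[(2-pentyl-1,3-dioxolan-2-yl)methyl]benzoate
Product: 12 benzyl 4-{[2,4-bis(benzyloxy)-6-(2-oxoheptyl)benzoyl]oxy}-2-hydroxy-6-(2-oxoheptyl)benzoate
Conditions: 2 M aq. HCl, THF, rt
Reagents that add atoms: water, O
Why: Mild aqueous acid hydrolysis of the two dioxolanes should free both ketones while the carboxyl is still a benzyl ester and three phenols are capped, which keeps enol-lactonisation slow; aryl and benzyl esters tolerate dilute acid at room temperature.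

**Step 9**
Reactants: 12 benzyl 4-{[2,4-bis(benzyloxy)-6-(2-oxoheptyl)benzoyl]oxy}-2-hydroxy-6-(2-oxoheptyl)benzoate
Product: 13 4-{[2,4-dihydroxy-6-(2-oxoheptyl)benzoyl]oxy}-2-hydroxy-6-(2-oxoheptyl)benzoic acid
Conditions: H2 (1 atm), 10% Pd/C, EtOAc, rt
Reagents that add atoms: none
Why: Neutral hydrogenolysis of the two benzyl ethers and the benzyl ester is the standard depside endgame; it should leave the aryl ester and the aliphatic ketones untouched.

**Compound list**
1 | 3,5-bis(benzyloxy)benzaldehyde | O=Cc1cc(OCc2ccccc2)cc(OCc2ccccc2)c1 | starting material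
2 | 1-nitrohexane | CCCCCC[N+](=O)[O-] | starting material
3 | (E)-1,3-bis(benzyloxy)-5-(2-nitrohept-1-en-1-yl)benzene | CCCCC/C(=C\c1cc(OCc2ccccc2)cc(OCc2ccccc2)c1)[N+](=O)[O-] | intermediate
4 | 1-[3,5-bis(benzyloxy)phenyl]heptan-2-imine (ketimine, not isolated) | CCCCCC(=N)Cc1cc(OCc2ccccc2)cc(OCc2ccccc2)c1 | intermediate
5 | 1-[3,5-bis(benzyloxy)phenyl]heptan-2-one | CCCCCC(=O)Cc1cc(OCc2ccccc2)cc(OCc2ccccc2)c1 | intermediate
6 | 2-[3,5-bis(benzyloxy)benzyl]-2-pentyl-1,3-dioxolane | CCCCCC1(Cc2cc(OCc3ccccc3)cc(OCc3ccccc3)c2)OCCO1 | intermediate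
7 | 2-[3,5-bis(benzyloxy)-2-iodobenzyl]-2-pentyl-1,3-dioxolane | CCCCCC1(Cc2cc(OCc3ccccc3)cc(OCc3ccccc3)c2I)OCCO1 | intermediate
8 | benzyl 2,4-bis(benzyloxy)-6-[(2-pentyl-1,3-dioxolan-2-yl)methyl]benzoate | CCCCCC1(Cc2cc(OCc3ccccc3)cc(OCc3ccccc3)c2C(=O)OCc2ccccc2)OCCO1 | intermediate
9 | 2,4-dihydroxy-6-[(2-pentyl-1,3-dioxolan-2-yl)methyl]benzoic acid (not isolated) | CCCCCC1(Cc2cc(O)cc(O)c2C(=O)O)OCCO1 | intermediate
10 | benzyl 2,4-dihydroxy-6-[(2-pentyl-1,3-dioxolan-2-yl)methyl]benzoate | CCCCCC1(Cc2cc(O)cc(O)c2C(=O)OCc2ccccc2)OCCO1 | intermediate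
11 | benzyl 4-{[2,4-bis(benzyloxy)-6-[(2-pentyl-1,3-dioxolan-2-yl)methyl]benzoyl]oxy}-2-hydroxy-6-[(2-pentyl-1,3-dioxolan-2-yl)methyl]benzoate | CCCCCC1(Cc2cc(OC(=O)c3c(OCc4ccccc4)cc(OCc4ccccc4)cc3CC3(CCCCC)OCCO3)cc(O)c2C(=O)OCc2ccccc2)OCCO1 | intermediate
12 | benzyl 4-{[2,4-bis(benzyloxy)-6-(2-oxoheptyl)benzoyl]oxy}-2-hydroxy-6-(2-oxoheptyl)benzoate | CCCCCC(=O)Cc1cc(OC(=O)c2c(OCc3ccccc3)cc(OCc3ccccc3)cc2CC(=O)CCCCC)cc(O)c1C(=O)OCc1ccccc1 | intermediate
13 | 4-{[2,4-dihydroxy-6-(2-oxoheptyl)benzoyl]oxy}-2-hydroxy-6-(2-oxoheptyl)benzoic acid | CCCCCC(=O)Cc1cc(OC(=O)c2c(O)cc(O)cc2CC(=O)CCCCC)cc(O)c1C(=O)O | target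

**Step count and risks**
Total steps: 9. Longest linear sequence: 9 (steps 1–9; iodide 7 enters twice, once through 8 and 10 and once directly in step 7).

Steps most likely to fail:

1. Step 7. The doubly ortho-substituted aroyl-palladium may be captured too slowly by the phenoxide, so that reduction of the iodide or acylation at the wrong phenol competes. Fallback, from 7 back to 11: iodine–magnesium exchange on 7 (i-PrMgCl·LiCl, THF, −20 °C) should give the arylmagnesium chloride F1, which is quenched with CO2 to 2,4-bis(benzyloxy)-6-[(2-pentyl-1,3-dioxolan-2-yl)methyl]benzoic acid F2. Steglich esterification of F2 with the 4-OH of 10 (DCC, DMAP, CH2Cl2, rt), the classical depside C–O bond formation, then gives 11.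

2. Step 8. During the hydrolysis an unmasked ketone enol may attack the neighbouring aryl ester under acid and expel the lower ring as its phenol (enol-lactonisation), or the depside ester may be cleaved. Fallback, from 11 back to 13: the order of deprotection is reversed. Hydrogenolysis of 11 (H2, Pd/C, EtOAc) should give the diketal acid 4-{[2,4-dihydroxy-6-[(2-pentyl-1,3-dioxolan-2-yl)methyl]benzoyl]oxy}-2-hydroxy-6-[(2-pentyl-1,3-dioxolan-2-yl)methyl]benzoic acid F3. Its own salicylic-type carboxyl then serves as the only acid for ketal hydrolysis in wet THF at 40–50 °C, with no mineral acid, giving 13 directly.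

3. Step 4. The electron-rich ring may be iodinated twice, or adventitious HI may open the dioxolane when the reaction has to be pushed. Fallback, from 1 back to 7: the iodine is introduced at the aldehyde stage, where the ring is deactivated and acid activation is harmless. NIS with catalytic TFA in MeCN should give 3,5-bis(benzyloxy)-2-iodobenzaldehyde F4. Nitroaldol condensation with 2 gives the iodo nitroalkene F5. Fe/AcOH converts it through the iodo ketimine F6 (not isolated) into 1-[3,5-bis(benzyloxy)-2-iodophenyl]heptan-2-one F7, and ketalisation with ethylene glycol (p-TsOH, toluene, Dean–Stark) gives 7.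

**Further compounds**
F1 | step 7 | {2,4-bis(benzyloxy)-6-[(2-pentyl-1,3-dioxolan-2-yl)methyl]phenyl}magnesium chloride | CCCCCC1(Cc2cc(OCc3ccccc3)cc(OCc3ccccc3)c2[Mg]Cl)OCCO1
F2 | step 7 | 2,4-bis(benzyloxy)-6-[(2-pentyl-1,3-dioxolan-2-yl)methyl]benzoic acid | CCCCCC1(Cc2cc(OCc3ccccc3)cc(OCc3ccccc3)c2C(=O)O)OCCO1
F3 | step 8 | 4-{[2,4-dihydroxy-6-[(2-pentyl-1,3-dioxolan-2-yl)methyl]benzoyl]oxy}-2-hydroxy-6-[(2-pentyl-1,3-dioxolan-2-yl)methyl]benzoic acid | CCCCCC1(Cc2cc(OC(=O)c3c(O)cc(O)cc3CC3(CCCCC)OCCO3)cc(O)c2C(=O)O)OCCO1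
F4 | step 4 | 3,5-bis(benzyloxy)-2-iodobenzaldehyde | O=Cc1cc(OCc2ccccc2)cc(OCc2ccccc2)c1I
F5 | step 4 | (E)-1,5-bis(benzyloxy)-2-iodo-3-(2-nitrohept-1-en-1-yl)benzene | CCCCC/C(=C\c1cc(OCc2ccccc2)cc(OCc2ccccc2)c1I)[N+](=O)[O-]
F6 | step 4 | 1-[3,5-bis(benzyloxy)-2-iodophenyl]heptan-2-imine | CCCCCC(=N)Cc1cc(OCc2ccccc2)cc(OCc2ccccc2)c1I
F7 | step 4 | 1-[3,5-bis(benzyloxy)-2-iodophenyl]heptan-2-one | CCCCCC(=O)Cc1cc(OCc2ccccc2)cc(OCc2ccccc2)c1I
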